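## Analysis of the target

The target is [(3R)-6-geranyl-3,5,7-trihydroxy-2,2-dimethylchroman-8-yl](phenyl)methanone, a benzoylphloroglucinol whose oxygenated arene is hexasubstituted. In chroman numbering, C8 carries the benzoyl group, C6 the (E)-geranyl chain, C5 and C7 free hydroxyls, and C4a/C8a are shared with a dihydropyran ring (O1, C2, C3, C4, C4a, C8a). The only stereocentre is C3 (R), a secondary carbinol between the quaternary C2 (two methyls and O1) and the benzylic methylene C4. Nothing else in the molecule can relay chirality to it, so its configuration has to come from a reagent or catalyst. The sensitive groups are the geranyl chain (two trisubstituted alkenes, open to epoxidation and to acid-induced cyclisation onto the flanking phenols), the very electron-rich arene, and the chelated ortho-hydroxy ketone.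

Three linked problems make the synthesis hard. The three phenolic oxygens of the parent benzophenone must be told apart, because only the one next to the benzoyl group may enter the ring. The C5 unit must be oxygenated at C3 while two further alkenes of the same kind are, or will be, present. A polar closure of the oxygen ring can go 5-exo as well as 6-endo.

The feature that invites the key move is the string O1–C8a–C4a–C4 with C4 an unsubstituted benzylic CH2. This is the skeleton of an ortho-quinone methide; extended by C3 and C2 it is a 1-oxatriene whose 6π closure makes O1–C2. The C3=C4 alkene that remains is a cis-disubstituted, aryl-conjugated alkene in a 2,2-dimethyl-2H-chromene, the best substrate class for manganese–salen epoxidation, and it is the only alkene in the molecule as long as the geranyl chain is added last.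

## Retrosynthetic reasoning

**10 to 8 and 9 (bond C6–C1' of the geranyl chain).** The geranyl chain is cut off first, so that its two alkenes never meet the oxidant that makes the C3–O bond or the hydrogenation that follows. In 8, C6 is the only unsubstituted ring carbon and lies between two phenolic hydroxyls. The forward reaction is therefore a C-alkylation of the phenoxide of 8 with 9 that has no regiochemical choice on the ring.

**8 to 6 through 7 (C4–H and two phenolic O–H bonds).** The C4 methylene is traced back to a benzylic C4–O bond of a 3,4-epoxide, and the two phenols to benzyl ethers. One catalytic hydrogenolysis then does three jobs: it cleaves the benzylic epoxide bond (giving 7) and both benzyl ethers (giving 8). The C3–O bond is not touched, so the stereocentre of 6 is carried into 8 unchanged.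

**6 to 5 (the epoxide oxygen on C3 and C4).** The stereocentre is cut back to the C3=C4 alkene of chromene 5. This is where the absolute configuration is set, by oxygen-atom transfer from a chiral manganese salen catalyst to the only alkene of 5. Choosing this bond turns the carbinol problem into the best-precedented substrate class for that epoxidation and avoids any competition with a prenyl-type alkene.

**5 to 2 and 3 through 4 (bonds O1–C2 and C4–C4a; key disconnection).** The whole pyran ring is removed in one cut. Retro-6π opening of 5 gives the ortho-quinone methide 4, and retro-condensation of 4 gives the phenol 2 and the five-carbon enal 3. The cut is made here because it forms the C–C bond to the arene and the C–O bond of the ring in one operation. The ring size is fixed by a pericyclic closure, so no 5-exo pathway exists. The regiochemistry is fixed because only one oxygen of 2 is free to become the carbonyl of 4. The precursor 2 is a one-step derivative of a purchased benzophenone, and 3 is a commodity aldehyde.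

**2 to 1 (two O–benzyl bonds).** The two benzyl ethers are the regiochemical control element of the key step and leave in the hydrogenolysis that is needed anyway. In 1 the two ortho-hydroxyls are equivalent, so bis-etherification that stops before the chelated hydroxyl gives a single compound.

## Alternatives that were turned down

**Alternative 1:** the textbook route, cutting only O1–C2.
- Disconnection and forward step: two C-alkylations of 1 give the geranyl prenyl benzophenone A1. Shi epoxidation of the prenyl alkene (fructose-derived ketone, KHSO5) gives epoxide A2, and acid-promoted 6-endo opening at the tertiary carbon closes the ring.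
- Why turned down: A1 has three trisubstituted alkenes that a dioxirane cannot tell apart. In A2 two phenols flank the epoxide and each can close 5-exo or 6-endo, so there are four modes of closure and nothing in the substrate selects one. The acid needed to favour the 6-endo mode is the reagent that cyclises geranyl chains onto neighbouring phenols. Reordering (epoxide before geranyl) would put an epoxide next to a phenoxide under the basic alkylation conditions and would add protecting-group steps.

**Alternative 2:** intermolecular hetero-Diels–Alder reaction of a methylene ortho-quinone methide, cutting O1–C2 and C3–C4.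
- Disconnection and forward step: Mannich base A3 of phenol 2 is thermolysed to the methylene quinone methide A4. This is trapped by 2-methylprop-1-enylboronic acid pinacol ester to give the 3-borylchroman A5, which is oxidised with retention to the carbinol.
- Why turned down: the well-behaved partners of ortho-quinone methides are enol ethers, and their polarity puts the oxygen at C2 and the methyls at C3, the wrong way round. The alkenylboronate has the right polarity but is a weak and unprecedented partner. The single stereocentre would arise on the dienophile carbon opposite an unsubstituted CH2 terminus, where a chiral catalyst has no handle, so A5 would be racemic. The sequence also needs three operations for what the chosen key step does in one.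

**Alternative 3:** cutting C4–C4a by a 6-endo Friedel–Crafts epoxy-arene cyclisation.
- Disconnection and forward step: the tertiary aryl ether epoxide A6 closes onto the free ring carbon under Lewis acid or fluorinated-alcohol activation.
- Why turned down: A6 requires a tertiary alkyl aryl ether on the most hindered and least nucleophilic (chelated) oxygen. Its epoxide would have to come from a monosubstituted vinyl group on a quaternary carbon, a poor substrate for asymmetric epoxidation, so a dihydroxylation and ring-closure detour would be needed. The Lewis acid that activates the epoxide also ionises the tertiary aryl ether bond. Four to five steps would be spent to reach A6, against one step to reach 5.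

Key step: step 2

Remark: chroman numbering (O1, C2, C3, C4, C4a, C5 to C8, C8a) is used for all bicyclic compounds; compounds 1, 3 and 9 are taken as purchased materials.

## Route

Step 1
Reactants: 1 (2,4,6-trihydroxyphenyl)(phenyl)methanone (2,4,6-trihydroxybenzophenone)
Product: 2 [2,4-bis(benzyloxy)-6-hydroxyphenyl](phenyl)methanone
Conditions: BnBr (2.1 equiv), K2CO3 (2.2 equiv), DMF, rt
Reagents that add atoms: benzyl bromide, BrCc1ccccc1
Why: Williamson etherification; the para hydroxyl and one ortho hydroxyl react, while the last ortho hydroxyl is locked in the six-membered hydrogen-bonded chelate with the benzoyl carbonyl and should stay free, and because the two ortho hydroxyls of 1 are equivalent only one bis-ether can form.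

Step 2
Reactants: 2 [2,4-bis(benzyloxy)-6-hydroxyphenyl](phenyl)methanone; 3 3-methylbut-2-enal
Product: 5 [5,7-bis(benzyloxy)-2,2-dimethyl-2H-chromen-8-yl](phenyl)methanone, via ortho-quinone methide 4 (not isolated)
Conditions: 3 (3 equiv), ethylenediammonium diacetate (20 mol%), xylene, 140 °C
Reagents that add atoms: none
Why: Amine-salt-catalysed Knoevenagel-type condensation of 3 at the ring carbon ortho to the free hydroxyl of 2, with loss of water, should give the vinylogous ortho-quinone methide 4, which forms the C4–C4a bond. Compound 4 is a 1-oxatriene (C8a=O, C4a=C4, C3=C2) and should close by a thermally allowed disrotatory oxa-6π electrocyclisation that forms O1–C2 and restores the aromatic ring; only the Z geometry drawn for 4 can close, and E/Z equilibration of the exocyclic alkene under the hot conditions is assumed. The closest known reaction type is the ethylenediammonium diacetate or pyridine mediated chromenylation of resorcinol- and phloroglucinol-type phenols with enals. The ring closed is the 2H-pyran ring, by a pericyclic 6π closure and not by a polar addition, so a five-membered alternative does not exist. No stereocentre is formed, since C2 carries two methyl groups. The selectivity needed is the choice of the ring oxygen, and it is secured by the substrate: the two other oxygens are benzyl ethers, so only the hydroxyl next to the benzoyl group can become the carbonyl of 4, which places the benzoyl group at C8 and the ethers at C5 and C7. The second free ring carbon of 2 lies between two ethers and cannot give a quinone methide, so attack there is unproductive and reversible. Attack at the carbonyl carbon rather than the β-carbon of 3 is expected because the β-carbon carries two methyl groups.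

Step 3
Reactants: 5 [5,7-bis(benzyloxy)-2,2-dimethyl-2H-chromen-8-yl](phenyl)methanone
Product: 6 [(3R,4R)-5,7-bis(benzyloxy)-3,4-epoxy-2,2-dimethyl-3,4-dihydro-2H-chromen-8-yl](phenyl)methanone
Conditions: (R,R)-N,N'-bis(3,5-di-tert-butylsalicylidene)-1,2-cyclohexanediaminomanganese chloride (5 mol%), 4-phenylpyridine N-oxide (20 mol%), aq. NaOCl (pH 11.3, Na2HPO4), CH2Cl2, 0 °C
Reagents that add atoms: sodium hypochlorite, [Na+].[O-]Cl
Why: Jacobsen–Katsuki epoxidation; C3=C4 is the only alkene of 5 and belongs to the benchmark class of cis-disubstituted, aryl-conjugated 2,2-dimethylchromenes. The oxo complex of pentavalent manganese should deliver oxygen to one enantioface, and by analogy with that class the (R,R) ligand is expected to give the (3R,4R) epoxide; the cis ring fusion is forced by the ring. The basic two-phase medium keeps the acid-labile epoxide away from acid, and 6 is used after filtration through base-washed silica.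

Step 4
Reactants: 6 [(3R,4R)-5,7-bis(benzyloxy)-3,4-epoxy-2,2-dimethyl-3,4-dihydro-2H-chromen-8-yl](phenyl)methanone
Product: 8 [(3R)-3,5,7-trihydroxy-2,2-dimethyl-3,4-dihydro-2H-chromen-8-yl](phenyl)methanone, via dibenzyl ether 7 (not isolated)
Conditions: H2 (1 atm), Pd/C (10%), EtOAc, rt
Reagents that add atoms: none
Why: Heterogeneous hydrogenolysis; the benzylic C4–O bond of the epoxide should be cleaved first to give 7, and the same catalyst then removes both benzyl ethers. The C3–O bond is never broken, so C3 keeps its configuration and its descriptor R (priorities O > C2 > C4 > H are unchanged). The twisted, doubly ortho-oxygenated diaryl ketone is expected to resist these mild conditions and becomes chelated once the 7-hydroxyl is free.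

Step 5
Reactants: 8 [(3R)-3,5,7-trihydroxy-2,2-dimethyl-3,4-dihydro-2H-chromen-8-yl](phenyl)methanone; 9 (2E)-1-bromo-3,7-dimethylocta-2,6-diene (geranyl bromide)
Product: 10 [(3R)-6-[(2E)-3,7-dimethylocta-2,6-dien-1-yl]-3,5,7-trihydroxy-2,2-dimethyl-3,4-dihydro-2H-chromen-8-yl](phenyl)methanone (target)
Conditions: 9 (1.05 equiv), DBU (1.1 equiv), THF, 0 °C to rt
Reagents that add atoms: none
Why: Base-mediated C-alkylation of an acylphloroglucinol-type phenoxide by SN2 reaction with the primary allylic bromide; C6 is the only unsubstituted ring carbon and is activated by both flanking hydroxyls, and the alkylated dienone should rearomatise by tautomerisation. The E alkene of 9 is carried through because the substitution takes place at the primary carbon, and the secondary 3-hydroxyl is not ionised by DBU.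

## Compound list

1 | (2,4,6-trihydroxyphenyl)(phenyl)methanone | O=C(c1ccccc1)c1c(O)cc(O)cc1O | starting material
2 | [2,4-bis(benzyloxy)-6-hydroxyphenyl](phenyl)methanone | O=C(c1ccccc1)c1c(O)cc(OCc2ccccc2)cc1OCc1ccccc1 | intermediate
3 | 3-methylbut-2-enal | CC(C)=CC=O | starting material
4 | (6Z)-2-benzoyl-3,5-bis(benzyloxy)-6-(3-methylbut-2-en-1-ylidene)cyclohexa-2,4-dien-1-one (ortho-quinone methide) | c1ccccc1COC1=CC(OCc2ccccc2)=C(C(=O)c2ccccc2)C(=O)/C1=C\C=C(C)C | intermediate (not isolated)
5 | [5,7-bis(benzyloxy)-2,2-dimethyl-2H-chromen-8-yl](phenyl)methanone | c1ccccc1COc1cc(OCc2ccccc2)c2c(c1C(=O)c1ccccc1)OC(C)(C)C=C2 | intermediate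
6 | [(3R,4R)-5,7-bis(benzyloxy)-3,4-epoxy-2,2-dimethyl-3,4-dihydro-2H-chromen-8-yl](phenyl)methanone | c1ccccc1COc1cc(OCc2ccccc2)c2c(c1C(=O)c1ccccc1)OC(C)(C)[C@@H]1O[C@H]21 | intermediate
7 | [(3R)-5,7-bis(benzyloxy)-3-hydroxy-2,2-dimethyl-3,4-dihydro-2H-chromen-8-yl](phenyl)methanone | c1ccccc1COc1cc(OCc2ccccc2)c2c(c1C(=O)c1ccccc1)OC(C)(C)[C@H](O)C2 | intermediate (not isolated)
8 | [(3R)-3,5,7-trihydroxy-2,2-dimethyl-3,4-dihydro-2H-chromen-8-yl](phenyl)methanone | Oc1cc(O)c2c(c1C(=O)c1ccccc1)OC(C)(C)[C@H](O)C2 | intermediate
9 | (2E)-1-bromo-3,7-dimethylocta-2,6-diene (geranyl bromide) | CC(C)=CCC/C(C)=C/CBr | starting material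
10 | [(3R)-6-[(2E)-3,7-dimethylocta-2,6-dien-1-yl]-3,5,7-trihydroxy-2,2-dimethyl-3,4-dihydro-2H-chromen-8-yl](phenyl)methanone | CC(C)=CCC/C(C)=C/Cc1c(O)c2c(c(C(=O)c3ccccc3)c1O)OC(C)(C)[C@H](O)C2 | target

## Step count and least certain steps

Total step count: 5. Longest linear sequence: 5 steps (1, 2, 5, 6, 8, 10).

**Step 2 (key step).**
- What may go wrong: the carbon–carbon bond formation may be sluggish, because the only free hydroxyl of 2 is held in a hydrogen bond to the benzoyl carbonyl and the ring carries an acyl group. Self-condensation of 3, or conjugate addition of a second molecule of 2 to the quinone methide, would then take over.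
- Fallback: the annulation is moved to a resorcinol-type nucleophile. Compound 1 is mono-benzylated at the para hydroxyl (BnBr, 1 equiv, NaHCO3, DMF) to [4-(benzyloxy)-2,6-dihydroxyphenyl](phenyl)methanone F1. F1 has one ortho hydroxyl that is not chelated, and its para oxygen is blocked, so the same condensation and electrocyclisation with 3 can only close onto an oxygen next to the benzoyl group, giving [5-(benzyloxy)-7-hydroxy-2,2-dimethyl-2H-chromen-8-yl](phenyl)methanone F2. Benzylation of the remaining chelated hydroxyl (BnBr, K2CO3, DMF, 60 °C) brings the material back to 5.

**Step 3.**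
- What may go wrong: the epoxide may ionise at C4 during reaction or isolation, because the cation is stabilised by O1 and by the 5- and 7-oxygens. Hypochlorite may chlorinate the ring at C6. The benzyloxy group at C5, next to C4, may erode the facial selectivity.
- Fallback: the stereocentre is set by ketone reduction instead. Compound 5 is epoxidised with dimethyldioxirane and the crude epoxide is rearranged with ZnI2 (Meinwald rearrangement, hydride shift from C3 to C4) to [5,7-bis(benzyloxy)-2,2-dimethyl-3-oxo-3,4-dihydro-2H-chromen-8-yl](phenyl)methanone F3. Corey–Bakshi–Shibata reduction with (S)-2-methyl-CBS-oxazaborolidine and catecholborane at −78 °C, with the oxygen-bearing quaternary carbon as the large group and the benzylic CH2 as the small one, is expected to give the R alcohol. This is 7, now isolated, and the hydrogenolysis of step 4 converts it to 8.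

**Step 4.**
- What may go wrong: the diaryl ketone may be over-reduced during the longer exposure that the two benzyl ethers need. If a benzyl ether leaves before the epoxide is cleaved, the free phenol can open the epoxide to a quinone methide, and tautomerisation of that species to an enol would erase C3.
- Fallback: the three tasks are separated. Compound 6 is treated with LiAlH4 (THF, −20 °C), which delivers hydride to the benzylic C4 and also reduces the ketone, to give (3R)-5,7-bis(benzyloxy)-8-[hydroxy(phenyl)methyl]-2,2-dimethyl-3,4-dihydro-2H-chromen-3-ol F4 as a mixture of carbinol epimers. MnO2 (CH2Cl2, rt) re-oxidises only the doubly benzylic carbinol and gives 7. BCl3 with pentamethylbenzene (CH2Cl2, −78 °C) then removes both benzyl groups without hydrogen and gives 8.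

**Step 5.**
- What may go wrong: O-alkylation at the 5- or 7-oxygen may compete with C-alkylation, and a second alkylation at C6 with loss of aromaticity may follow.
- Fallback: the bond is made by cross-coupling instead of phenoxide alkylation. Compound 8 is iodinated at its only free ring carbon (N-iodosuccinimide, MeCN, 0 °C) to [(3R)-3,5,7-trihydroxy-6-iodo-2,2-dimethyl-3,4-dihydro-2H-chromen-8-yl](phenyl)methanone F5. Stille coupling of F5 with (E)-geranyltributylstannane under Pd(PPh3)4 (a complex of zerovalent palladium) in DMF at 80 °C is expected to bond the unsubstituted allyl terminus to C6 with retention of the E alkene, and gives 10 directly.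

## Further compounds

F1 | step 2 | [4-(benzyloxy)-2,6-dihydroxyphenyl](phenyl)methanone | O=C(c1ccccc1)c1c(O)cc(OCc2ccccc2)cc1O
F2 | step 2 | [5-(benzyloxy)-7-hydroxy-2,2-dimethyl-2H-chromen-8-yl](phenyl)methanone | Oc1cc(OCc2ccccc2)c2c(c1C(=O)c1ccccc1)OC(C)(C)C=C2
F3 | step 3 | [5,7-bis(benzyloxy)-2,2-dimethyl-3-oxo-3,4-dihydro-2H-chromen-8-yl](phenyl)methanone | c1ccccc1COc1cc(OCc2ccccc2)c2c(c1C(=O)c1ccccc1)OC(C)(C)C(=O)C2
F4 | step 4 | (3R)-5,7-bis(benzyloxy)-8-[hydroxy(phenyl)methyl]-2,2-dimethyl-3,4-dihydro-2H-chromen-3-ol, both epimers at the carbinol carbon | c1ccccc1COc1cc(OCc2ccccc2)c2c(c1C(O)c1ccccc1)OC(C)(C)[C@H](O)C2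
F5 | step 5 | [(3R)-3,5,7-trihydroxy-6-iodo-2,2-dimethyl-3,4-dihydro-2H-chromen-8-yl](phenyl)methanone | Oc1c(I)c(O)c2c(c1C(=O)c1ccccc1)OC(C)(C)[C@H](O)C2
A1 | alternative 1 | [3-[(2E)-3,7-dimethylocta-2,6-dien-1-yl]-2,4,6-trihydroxy-5-(3-methylbut-2-en-1-yl)phenyl](phenyl)methanone | CC(C)=CCC/C(C)=C/Cc1c(O)c(CC=C(C)C)c(O)c(C(=O)c2ccccc2)c1O
A2 | alternative 1 | [3-{[(2R)-3,3-dimethyloxiran-2-yl]methyl}-5-[(2E)-3,7-dimethylocta-2,6-dien-1-yl]-2,4,6-trihydroxyphenyl](phenyl)methanone | CC(C)=CCC/C(C)=C/Cc1c(O)c(C[C@H]2OC2(C)C)c(O)c(C(=O)c2ccccc2)c1O
A3 | alternative 2 | {4,6-bis(benzyloxy)-3-[(dimethylamino)methyl]-2-hydroxyphenyl}(phenyl)methanone | CN(C)Cc1c(O)c(C(=O)c2ccccc2)c(OCc2ccccc2)cc1OCc1ccccc1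
A4 | alternative 2 | 2-benzoyl-3,5-bis(benzyloxy)-6-methylidenecyclohexa-2,4-dien-1-one | C=C1C(OCc2ccccc2)=CC(OCc2ccccc2)=C(C(=O)c2ccccc2)C1=O
A5 | alternative 2 | [5,7-bis(benzyloxy)-2,2-dimethyl-3-(4,4,5,5-tetramethyl-1,3,2-dioxaborolan-2-yl)-3,4-dihydro-2H-chromen-8-yl](phenyl)methanone, racemic | c1ccccc1COc1cc(OCc2ccccc2)c2c(c1C(=O)c1ccccc1)OC(C)(C)C(B1OC(C)(C)C(C)(C)O1)C2
A6 | alternative 3 | [2,4-bis(benzyloxy)-6-({2-[(2R)-oxiran-2-yl]propan-2-yl}oxy)phenyl](phenyl)methanone | c1ccccc1COc1cc(OCc2ccccc2)c(C(=O)c2ccccc2)c(OC(C)(C)[C@H]2CO2)c1
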